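# Proposed synthesis of CNP0562063.1 (compound 28) by a transannular Diels–Alder route

## Analysis of the target

Compound 28 is a labdane: a trans-fused decalin (ring A = C1–C5/C10, ring B = C5–C10) with a methyl group and the C19 carboxylic acid on C4, a hydroxymethyl group (C17) on C8, and on C9 a two-carbon chain (C11, C12) ending in an α-substituted butenolide (C13=C14, C15–O, C16=O). Labdane numbering is used for every compound below, and α/β refer to the usual drawing in which the C10 methyl (C20) is β. All five stereocentres lie in the decalin, (4S,5R,8R,9S,10R): C4 is quaternary with the acid β and axial, syn to C20; C5 has H α; C10 is quaternary; C9 has H α and its chain β, equatorial; C8 has H β and C17 α, equatorial and trans to the C9 chain. The butenolide is sensitive to base, hydride and nucleophiles, so it should be introduced last. The axial neopentyl acid cannot be released from an ordinary ester under conditions the butenolide survives, so it needs a latent form that is unmasked by oxidation. The difficulty lies in the two quaternary carbons C4 and C10 flanking C5, the contiguous tetrad C5–C10–C9–C8, the absolute configuration, and three oxidised carbons (C16, C17, C19) that must be kept apart. The strategy rests on ring B: its bonds C5–C10 and C8–C9 are the two σ-bonds of a [4+2] adduct of a C5=C6–C7=C8 diene and a C9=C10 alkene. C11 and C17 sit on the neighbouring carbons C9 and C8; if C11 is a carboxyl carbon esterified by the C17 oxygen, the triene becomes a thirteen-membered lactone and the cycloaddition is transannular. C4 is then the only stereocentre of the macrocycle, and a nitrile, the smallest carboxyl equivalent, is carried there.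

## Retrosynthetic reasoning

**C12–C13.** The butenolide of 28 is cut off as a whole at the sp3–sp2 bond C12–C13, which leads to the vinyl hydroxy acid 25 and the bromobutenolide 26. Cutting here means the lactone never meets a hydride or a strong base. Forward, the vinyl group has to be hydroborated at C12 and the alkyl group coupled to C13 under palladium catalysis.

**C19.** The acid of 25 is traced through the aldehyde 24 to the nitrile of 22. Forward, one hydride reagent both returns C17 to the alcohol and takes the nitrile to the aldimine 23, and a mild oxidation finishes the acid. No ester has to be cleaved at the hindered axial position.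

**C8.** The equatorial formyl group of 22 comes from the axial epimer 21 and that from the alcohol 20. The cycloaddition can only deliver C17 β, because C17 and C11 are tied in one ester bridge. C17 β is axial and 1,3-diaxial to C20, so equilibration through the aldehyde must give the α epimer.

**C11–C12.** The vinyl group of 20 is disconnected to the lactol 18, through its open form 19, and on to the saturated lactone 17 and the cycloadduct 16. The lactone carbonyl C11 thus becomes the first carbon of the side chain, and the same operation frees the C17 hydroxyl. The C6=C7 alkene left by the cycloaddition is removed first, while no other alkene is present.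

**C5–C10 and C8–C9 (key disconnection).** Both bonds of ring B in 16 are cut in one retro-[4+2] step to the thirteen-membered triene lactone 15. This removes rings A and B and the stereocentres C5, C9 and C10 (and C8) at once and leaves one stereocentre, C4. Forward, the E,E diene must add across the E enoate with the C1–C4 tether exo and the ester bridge endo, on the face set by C4.

**O–C11.** The macrolactone 15 is opened at the ester C–O bond to the hydroxy acid 13, made from the ethyl ester 12. A lactonisation is chosen because it uses the two functional groups that the later steps need anyway.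

**C6–C7 and C5=C6.** The E,E dienol of 12 is cut at C6–C7 into the vinyl iodide 10 and the stannane 11, and 10 is traced to the aldehyde 9. This brings C17 in at the alcohol oxidation level, so the enoate ester at C11 never has to be told apart from a second ester.

**C1–C10.** The E trisubstituted enoate of 9 (through alcohol 8 and borane 7) is cut at the sp3–sp2 bond C1–C10 into the alkene 6 and the enol triflate 2, which is made from 1. The alkene geometry is fixed in 2 and carried over unchanged, which avoids an olefination of a methyl ketone with its E/Z mixture.

**C3–C4.** Alcohol 6 comes from the ester 5, and 5 from 3 and 4 by cutting the bond C3–C4. An activated allylic electrophile is chosen so that the enantioselective alkylation is fast at low temperature. This is the only stereocentre set by an external chiral agent.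

## Alternatives that were turned down

**Alternative 1:** Rings A and B are disconnected at C4–C5 and C9–C10 to the acyclic β-keto ester diene A2, which carries a chiral ester group. In the forward step a trivalent manganese carboxylate oxidises A2 to the C4 radical, which closes ring A and then ring B. A divalent copper salt oxidises the final C8 radical to the exocyclic alkene of A1. In its favour, both rings, both quaternary carbons and four stereocentres (C4, C5, C9, C10) arise in one step from a polyene that is quick to assemble. C19 arrives at the carboxyl level and C11–C12 are already in place. On steps to the bicycle, and in avoiding a macrocyclisation, this is stronger than the chosen route. Against it, the absolute configuration depends on a remote ester auxiliary steering a planar radical. A1 also carries a C3 ketone that must be removed, and an 8(17) alkene whose hydroboration face at C8 is not secured. The hindered axial auxiliary ester cannot be cleaved once the butenolide is present. The chosen strategy offers instead a catalytically set C4 whose information is passed on through a closed pericyclic transition state, no surplus oxygen, and C11 and C17 delivered already differentiated.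

**Alternative 2:** Only ring B is disconnected, at C8–C9, to the ring A compound A4, which bears an enol ether chain on C5 and an allylsilane on C10. In the forward step, constant-current anodic oxidation in an alcohol solvent makes the enol ether radical cation. The allylsilane attacks it at C8, the silyl group is lost, and the solvent captures C17 as the acetal A3. In its favour, A3 has C17 at the aldehyde level with C8 already in the final orientation, so no inversion is needed, where the chosen route spends two steps. A3 also has the same C9 vinyl handle as 20–25, and no chemical oxidant is used. Against it, the C4/C5/C10 triad with both quaternary carbons must already exist in A4, so the hard part is moved into a long substrate synthesis. The attacking carbon C9 is neopentyl, and its configuration relative to C10 is not fixed by geometry. The C19 methyl ester would have to be cleaved late under conditions that endanger the butenolide. The chosen strategy builds both rings and C5, C9 and C10 from a precursor with one stereocentre and keeps C19 as a nitrile.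

**Alternative 3:** The butenolide is disconnected at C13–C16 and O–C16 to the alkynol A6. In the forward step, zerovalent palladium with a diphosphine under syngas adds hydride and an acyl group across the alkyne, and the C15 hydroxyl closes the lactone A5. In its favour, the regiochemistry follows from the mechanism, since only an acyl group on C13 can close a five-membered ring. The conditions are neutral, and on this point it is stronger than the base-mediated coupling with 26 used here. Against it, it is an end-game tactic that leaves the decalin and its five stereocentres unsolved. It needs pressurised gas and extra C–C bond formation to build A6. A5 still carries a hindered C19 methyl ester and a silyl ether to be removed after the butenolide exists. The chosen strategy attaches the ready-made butenolide in the last step with the acid and alcohol already free, and it solves the core in the same plan.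

Key step: step 10

Assumption: 3, 11 and 26 are bought, and step 2 is taken to give (R)-5, with the face chosen by the catalyst enantiomer.

## Route

Step 1
Reactants: 1 ethyl acetoacetate
Product: 2 ethyl (2E)-3-{[(trifluoromethyl)sulfonyl]oxy}but-2-enoate
Conditions: Tf2O, aq. Me4NOH, hexanes, 5 °C → rt
Reagents that add atoms: trifluoromethanesulfonic anhydride, O=S(=O)(OS(=O)(=O)C(F)(F)F)C(F)(F)F
Why: Enol triflate formation from a β-keto ester: with the non-coordinating tetramethylammonium counter-ion the enolate is not chelated and should be O-sulfonylated as its E form (OTf trans to the ester), whereas a lithium base would give the chelated Z isomer. This geometry is what later places C1 trans to C11.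

Step 2
Reactants: 3 tert-butyl 2-cyanopropanoate; 4 allyl bromide
Product: 5 tert-butyl (2R)-2-cyano-2-methylpent-4-enoate
Conditions: homochiral N-spiro bis(binaphthyl)ammonium bromide with 3,4,5-trifluorophenyl groups (1–2 mol %, enantiomer giving (R)-5), CsOH·H2O, PhMe, −40 °C
Reagents that add atoms: none
Why: Asymmetric phase-transfer alkylation of an α-cyano ester: the enolate of 3 enters toluene as a tight ion pair with the C2-symmetric ammonium cation, which shields one face, and the reactive allylic bromide should be attacked at −40 °C faster than by any uncatalysed path. This sets the quaternary carbon C4 (R in 5, 4S in 28) by catalyst control; the linear nitrile removes any E/Z ambiguity on that side of the enolate, and 5 has no α-hydrogen and cannot racemise.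

Step 3
Reactants: 5 tert-butyl (2R)-2-cyano-2-methylpent-4-enoate
Product: 6 (2R)-2-(hydroxymethyl)-2-methylpent-4-enenitrile
Conditions: LiBH4, THF, MeOH (1 equiv), 0 °C → rt
Reagents that add atoms: none
Why: Chemoselective borohydride reduction: LiBH4 should reduce the ester, made more electrophilic by the α-nitrile, to the primary alcohol and leave the nitrile and the alkene alone. The quaternary stereocentre is not touched.

Step 4
Reactants: 6 (2R)-2-(hydroxymethyl)-2-methylpent-4-enenitrile; 2 ethyl (2E)-3-{[(trifluoromethyl)sulfonyl]oxy}but-2-enoate
Product: 8 ethyl (2E,7R)-7-cyano-8-hydroxy-3,7-dimethyloct-2-enoate, via B-alkyl-9-BBN adduct 7 (not isolated)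
Conditions: 9-BBN-H (2.2 equiv), THF, 0 °C → rt; then 2, PdCl2(dppf) (5 mol %), AsPh3, aq. K3PO4, DMF, rt
Reagents that add atoms: none
Why: Hydroboration followed by B-alkyl Suzuki–Miyaura coupling: 9-BBN adds to the terminal alkene with boron on C1 (one more equivalent is held on the hydroxyl group and released by the aqueous base), and the alkyl group is transferred to the enol triflate on palladium with retention of the alkene geometry. The C1–C10 bond and the E trisubstituted enoate are made in one flask; no stereocentre is formed.

Step 5
Reactants: 8 ethyl (2E,7R)-7-cyano-8-hydroxy-3,7-dimethyloct-2-enoate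
Product: 9 ethyl (2E,7R)-7-cyano-3,7-dimethyl-8-oxooct-2-enoate
Conditions: Dess–Martin periodinane, NaHCO3, CH2Cl2, 0 °C → rt
Reagents that add atoms: none
Why: Dess–Martin oxidation of a neopentyl primary alcohol under buffered, non-basic conditions; the aldehyde has no α-hydrogen and the enoate is inert.

Step 6
Reactants: 9 ethyl (2E,7R)-7-cyano-3,7-dimethyl-8-oxooct-2-enoate
Product: 10 ethyl (2E,7S,8E)-7-cyano-9-iodo-3,7-dimethylnona-2,8-dienoate
Conditions: CrCl2 (6 equiv), CHI3 (2 equiv), THF, 0 °C → rt
Reagents that add atoms: iodoform, IC(I)I
Why: Takai olefination: the geminal dichromium species formed from iodoform and CrCl2 adds to the aldehyde and eliminates to give the E vinyl iodide (C5=C6). The reagent is not basic, so the α-cyano aldehyde should not be deformylated, and ester and nitrile are tolerated; the descriptor at C4 changes to S only because the priorities change.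

Step 7
Reactants: 10 ethyl (2E,7S,8E)-7-cyano-9-iodo-3,7-dimethylnona-2,8-dienoate; 11 (2E)-3-(tributylstannyl)prop-2-en-1-ol
Product: 12 ethyl (2E,7S,8E,10E)-7-cyano-12-hydroxy-3,7-dimethyldodeca-2,8,10-trienoate
Conditions: Pd2(dba)3 (2.5 mol %), AsPh3 (20 mol %), DMF, rt
Reagents that add atoms: none
Why: Stille coupling of an alkenyl iodide with an alkenylstannane on zerovalent palladium; both partners react with retention, so the C6–C7 bond is formed inside an E,E diene, and the free allylic alcohol needs no protection.

Step 8
Reactants: 12 ethyl (2E,7S,8E,10E)-7-cyano-12-hydroxy-3,7-dimethyldodeca-2,8,10-trienoate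
Product: 13 (2E,7S,8E,10E)-7-cyano-12-hydroxy-3,7-dimethyldodeca-2,8,10-trienoic acid
Conditions: LiOH·H2O, THF/MeOH/H2O, rt; then 1 M HCl to pH 4, 0 °C
Reagents that add atoms: lithium hydroxide, [Li+].[OH-]
Why: Saponification of the ethyl enoate; the tertiary nitrile is too hindered to hydrolyse at room temperature, and the mild, cold acidification avoids ionising the dienyl alcohol.

Step 9
Reactants: 13 (2E,7S,8E,10E)-7-cyano-12-hydroxy-3,7-dimethyldodeca-2,8,10-trienoic acid
Product: 15 (3E,8S,9E,11E)-4,8-dimethyl-2-oxo-1-oxacyclotrideca-3,9,11-triene-8-carbonitrile, via mixed anhydride 14 (not isolated)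
Conditions: 2,4,6-Cl3C6H2COCl, Et3N, THF, rt; then slow addition to DMAP, PhMe (0.001 M), rt
Reagents that add atoms: none
Why: Yamaguchi macrolactonisation: the mixed anhydride forms at the carboxyl group and, at high dilution, DMAP transfers the acyl group to the primary allylic hydroxyl of the same molecule, closing the thirteen-membered ring. Three E alkenes and the quaternary carbon leave the chain few rotors, which should favour ring closure over oligomerisation; room temperature keeps 15 from reacting on.

Step 10
Reactants: 15 (3E,8S,9E,11E)-4,8-dimethyl-2-oxo-1-oxacyclotrideca-3,9,11-triene-8-carbonitrile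
Product: 16 tricyclic 11,17-lactone 19-nitrile with a C6=C7 alkene (C17 β; nitrile β)
Conditions: PhMe (0.005 M), BHT (cat.), sealed tube, 180 °C
Reagents that add atoms: none
Why: Heating should bring the s-cis conformer of the diene C5=C6–C7=C8 and the enoate alkene C9=C10, which face each other across the thirteen-membered ring, into a concerted suprafacial [4+2] cycloaddition that forms C5–C10 and C8–C9 and the C6=C7 alkene; the closest known reaction type is the transannular Diels–Alder reaction of thirteen- and fourteen-membered macrocyclic trienes. Ring A closes as a six-membered carbocycle through a chair-like C1–C2–C3–C4 tether held exo to the diene, ring B is the new cyclohexene (boat-like in the transition state), and the three-atom ester bridge, which can span the new C8–C9 bond only from the endo side, becomes a cis-fused five-membered lactone as the macrocycle contracts. The E geometry of the dienophile places C11 and the C10 methyl cis (both β, H9 α) and, with the exo tether, gives the trans A/B fusion at C10 and C5 (H5 α). The E,E geometry of the diene places C4 and C17 cis, so C8 is formed with C17 β, cis to C11 as the lactone requires. The selectivity the step needs is diastereofacial: of the two chair-like tethers, the one with the small nitrile axial and syn to the C10 methyl avoids a methyl/methyl 1,3-diaxial contact, so the S centre C4 should dictate the configuration of C10, C5, C9 and C8. The lactone carbonyl on C9 lowers the LUMO of the otherwise unreactive β,β-disubstituted alkene, and the ring pays the entropy cost in advance.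

Step 11
Reactants: 16 tricyclic 11,17-lactone 19-nitrile with a C6=C7 alkene
Product: 17 saturated tricyclic 11,17-lactone 19-nitrile
Conditions: H2 (1 atm), 10% Pd/C, EtOAc, rt
Reagents that add atoms: none
Why: Heterogeneous hydrogenation of the cis-disubstituted C6=C7 alkene; the lactone and the hindered tertiary nitrile should not be reduced at 1 atm, and no stereocentre is created.

Step 12
Reactants: 17 saturated tricyclic 11,17-lactone 19-nitrile
Product: 18 lactol (C11 hemiacetal; both anomers)
Conditions: i-Bu2AlH (1.1 equiv), CH2Cl2, −78 °C; aq. KNaC4H4O6
Reagents that add atoms: none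
Why: Partial reduction of a lactone to the lactol with one equivalent of i-Bu2AlH at −78 °C, where the tetrahedral aluminium alkoxide is stable. The axial neopentyl nitrile, shielded by the C10 methyl, should react much more slowly and be kept.

Step 13
Reactants: 18 lactol (C11 hemiacetal; both anomers)
Product: 20 9β-vinyl 8β-(hydroxymethyl) nitrile, via hydroxy aldehyde 19 (not isolated)
Conditions: Ph3PCH3Br, KOt-Bu (4 equiv each), THF, 0 → 50 °C
Reagents that add atoms: methyltriphenylphosphonium bromide, C[P+](c1ccccc1)(c1ccccc1)c1ccccc1.[Br-]
Why: Wittig methylenation of a lactol through its open tautomer 19: the ylide turns C11 into the inner vinyl carbon and sets the C17 hydroxyl free. Excess ylide allows for the alkoxide, and the C9 formyl group is already equatorial, so no change at C9 is expected.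

Step 14
Reactants: 20 9β-vinyl 8β-(hydroxymethyl) nitrile
Product: 21 9β-vinyl 8β-formyl nitrile (formyl axial)
Conditions: Dess–Martin periodinane, NaHCO3, CH2Cl2, 0 °C → rt
Reagents that add atoms: none
Why: Dess–Martin oxidation of the primary C17 alcohol to the aldehyde under neutral conditions; nitrile and alkene are inert.

Step 15
Reactants: 21 9β-vinyl 8β-formyl nitrile (formyl axial)
Product: 22 9β-vinyl 8α-formyl nitrile (formyl equatorial)
Conditions: DBU (0.5 equiv), CH2Cl2, rt
Reagents that add atoms: none
Why: Base-mediated epimerisation through the enolate: the axial formyl group, which has a 1,3-diaxial contact with the C10 methyl, should go over to the equatorial position, trans to the C9 vinyl group. This thermodynamic control sets C8 as in 28 (H β, C17 α).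

Step 16
Reactants: 22 9β-vinyl 8α-formyl nitrile (formyl equatorial)
Product: 24 17-hydroxy 19-aldehyde with the C9 vinyl group, via C19 aldimine 23 (not isolated)
Conditions: i-Bu2AlH (3.5 equiv), PhMe, −78 °C → rt; then 1 M HCl, THF, 0 °C → rt
Reagents that add atoms: water, O
Why: Hydride reduction with excess i-Bu2AlH: the C17 aldehyde gives the alcohol at once, and the nitrile takes up one hydride to give the N-aluminated aldimine 23, which does not react further and is hydrolysed by dilute acid to the C19 aldehyde. The vinyl group is inert, and C8 no longer has a carbonyl group next to it.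

Step 17
Reactants: 24 17-hydroxy 19-aldehyde with the C9 vinyl group
Product: 25 17-hydroxy-13,14,15,16-tetranor-8βH-labd-11-en-19-oic acid
Conditions: NaClO2, NaH2PO4, 2-methylbut-2-ene, t-BuOH/H2O, rt
Reagents that add atoms: sodium chlorite, [Na+].[O-]Cl=O
Why: Pinnick oxidation: chlorous acid oxidises the hindered, non-enolisable C19 aldehyde to the acid, and 2-methylbut-2-ene takes up the hypochlorous acid so that the vinyl group and the primary alcohol are spared.

Step 18
Reactants: 25 17-hydroxy-13,14,15,16-tetranor-8βH-labd-11-en-19-oic acid; 26 3-bromofuran-2(5H)-one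
Product: 28 (1S,4aR,5S,6R,8aR)-6-(hydroxymethyl)-1,4a-dimethyl-5-[2-(2-oxo-2,5-dihydrofuran-3-yl)ethyl]decahydronaphthalene-1-carboxylic acid, via tris(9-BBN) adduct 27 (not isolated)
Conditions: 9-BBN-H (3.5 equiv), THF, rt → 40 °C; then 26, PdCl2(dppf) (10 mol %), AsPh3, aq. K3PO4, DMF, rt; 1 M HCl work-up
Reagents that add atoms: none
Why: Hydroboration followed by B-alkyl Suzuki–Miyaura coupling with an α-halo-α,β-unsaturated lactone: 9-BBN adds to the vinyl group with boron on C12 (two more equivalents are held as O–B bonds on the hydroxyl and carboxyl groups and released by the aqueous base), and the alkyl group is transferred to C13 of 26 at room temperature. The C12–C13 bond is formed with the butenolide intact, no stereocentre is involved, and the acidic work-up returns the free acid and alcohol.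

## Compound list

1 | ethyl acetoacetate (ethyl 3-oxobutanoate) | CCOC(=O)CC(C)=O | starting material
2 | ethyl (2E)-3-{[(trifluoromethyl)sulfonyl]oxy}but-2-enoate | CCOC(=O)/C=C(\C)OS(=O)(=O)C(F)(F)F | intermediate
3 | tert-butyl 2-cyanopropanoate (racemic) | CC(C#N)C(=O)OC(C)(C)C | starting material
4 | allyl bromide (3-bromoprop-1-ene) | C=CCBr | starting material
5 | tert-butyl (2R)-2-cyano-2-methylpent-4-enoate | CC(C)(C)OC(=O)[C@@](C)(C#N)CC=C | intermediate
6 | (2R)-2-(hydroxymethyl)-2-methylpent-4-enenitrile | OC[C@@](C)(C#N)CC=C | intermediate
7 | (2R)-5-(9-borabicyclo[3.3.1]nonan-9-yl)-2-[(9-borabicyclo[3.3.1]nonan-9-yloxy)methyl]-2-methylpentanenitrile | O(B1C2CCCC1CCC2)C[C@@](C)(C#N)CCCB1C2CCCC1CCC2 | intermediate (not isolated)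
8 | ethyl (2E,7R)-7-cyano-8-hydroxy-3,7-dimethyloct-2-enoate | OC[C@@](C)(C#N)CCC/C(C)=C/C(=O)OCC | intermediate
9 | ethyl (2E,7R)-7-cyano-3,7-dimethyl-8-oxooct-2-enoate | O=C[C@@](C)(C#N)CCC/C(C)=C/C(=O)OCC | intermediate
10 | ethyl (2E,7S,8E)-7-cyano-9-iodo-3,7-dimethylnona-2,8-dienoate | I/C=C/[C@@](C)(C#N)CCC/C(C)=C/C(=O)OCC | intermediate
11 | (2E)-3-(tributylstannyl)prop-2-en-1-ol | OC/C=C/[Sn](CCCC)(CCCC)CCCC | starting material
12 | ethyl (2E,7S,8E,10E)-7-cyano-12-hydroxy-3,7-dimethyldodeca-2,8,10-trienoate | OC/C=C/C=C/[C@@](C)(C#N)CCC/C(C)=C/C(=O)OCC | intermediate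
13 | (2E,7S,8E,10E)-7-cyano-12-hydroxy-3,7-dimethyldodeca-2,8,10-trienoic acid | OC/C=C/C=C/[C@@](C)(C#N)CCC/C(C)=C/C(=O)O | intermediate
14 | mixed anhydride of 13 with 2,4,6-trichlorobenzoic acid | OC/C=C/C=C/[C@@](C)(C#N)CCC/C(C)=C/C(=O)OC(=O)c1c(Cl)cc(Cl)cc1Cl | intermediate (not isolated)
15 | (3E,8S,9E,11E)-4,8-dimethyl-2-oxo-1-oxacyclotrideca-3,9,11-triene-8-carbonitrile | C1/C=C/C=C/[C@@](C)(C#N)CCC/C(C)=C/C(=O)O1 | intermediate
16 | 17-hydroxy-12,13,14,15,16-pentanor-8αH-labd-6-en-11-oic acid 19-nitrile, 11,17-lactone (C20 β, 5α-H, 9α-H, 8α-H with C17 β; nitrile β and axial; cis-fused γ-lactone on the β face) | C[C@]12CCC[C@](C)(C#N)[C@@H]1C=C[C@H](COC3=O)[C@@H]23 | intermediate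
17 | 6,7-dihydro derivative of 16 (saturated tricyclic lactone nitrile, same configuration) | C[C@]12CCC[C@](C)(C#N)[C@@H]1CC[C@H](COC3=O)[C@@H]23 | intermediate
18 | lactol of 17 (C11 hemiacetal, both anomers) | C[C@]12CCC[C@](C)(C#N)[C@@H]1CC[C@H](COC3O)[C@@H]23 | intermediate
19 | 17-hydroxy-11-oxo-12,13,14,15,16-pentanor-8αH-labdane-19-nitrile (open tautomer of 18; 9β-formyl, 8β-hydroxymethyl) | C[C@]12CCC[C@](C)(C#N)[C@@H]1CC[C@H](CO)[C@@H]2C=O | intermediate (not isolated)
20 | 17-hydroxy-13,14,15,16-tetranor-8αH-labd-11-ene-19-nitrile (9β-vinyl; 8β-hydroxymethyl, axial) | C[C@]12CCC[C@](C)(C#N)[C@@H]1CC[C@H](CO)[C@@H]2C=C | intermediate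
21 | 17-oxo-13,14,15,16-tetranor-8αH-labd-11-ene-19-nitrile (8β-formyl, axial) | C[C@]12CCC[C@](C)(C#N)[C@@H]1CC[C@H](C=O)[C@@H]2C=C | intermediate
22 | 17-oxo-13,14,15,16-tetranor-8βH-labd-11-ene-19-nitrile (8α-formyl, equatorial) | C[C@]12CCC[C@](C)(C#N)[C@@H]1CC[C@@H](C=O)[C@@H]2C=C | intermediate
23 | C19 aldimine of 24 (N-aluminated in the flask, drawn as N–H; 17-hydroxy, 8βH) | C[C@]12CCC[C@](C)(C=N)[C@@H]1CC[C@@H](CO)[C@@H]2C=C | intermediate (not isolated)
24 | 17-hydroxy-13,14,15,16-tetranor-8βH-labd-11-en-19-al | C[C@]12CCC[C@](C)(C=O)[C@@H]1CC[C@@H](CO)[C@@H]2C=C | intermediate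
25 | 17-hydroxy-13,14,15,16-tetranor-8βH-labd-11-en-19-oic acid (9β-vinyl; 8α-hydroxymethyl; acid β) | C[C@]12CCC[C@](C)(C(=O)O)[C@@H]1CC[C@@H](CO)[C@@H]2C=C | intermediate
26 | 3-bromofuran-2(5H)-one | O=C1OCC=C1Br | starting material
27 | 12-(9-borabicyclo[3.3.1]nonan-9-yl) adduct of 25 with the 17-O and 19-carboxyl groups as 9-BBN borinates | C[C@]12CCC[C@](C)(C(=O)OB3C4CCCC3CCC4)[C@@H]1CC[C@@H](COB3C4CCCC3CCC4)[C@@H]2CCB3C4CCCC3CCC4 | intermediate (not isolated)
28 | (1S,4aR,5S,6R,8aR)-6-(hydroxymethyl)-1,4a-dimethyl-5-[2-(2-oxo-2,5-dihydrofuran-3-yl)ethyl]decahydronaphthalene-1-carboxylic acid (17-hydroxy-8βH-labd-13-en-16,15-olid-19-oic acid) | C[C@]12CCC[C@](C)(C(=O)O)[C@@H]1CC[C@@H](CO)[C@@H]2CCC1=CCOC1=O | target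

## Step count and least certain steps

Total: 18 steps. Longest linear sequence: 17 steps (steps 2 to 18, from 3); step 1 is a one-step side branch.

**Step 10 (key step).** The cycloaddition may be too slow to compete with decomposition or alkene isomerisation at the temperature it needs. The ester bridge has to take up the lactone-like s-cis geometry, and the bond that should lead on electronic grounds, C5–C10, is also the most hindered, since it joins a neopentyl carbon to a nascent quaternary carbon. Face selection by C4 may also be incomplete, because it rests only on the size difference between nitrile and methyl in a transition state where the 1,3-diaxial contact is not yet fully developed. The fallback gives up the macrocycle but forms the same two bonds, and sets out from 12. Silylation (TBSCl, imidazole, DMF) gives the tert-butyldimethylsilyl ether F1. Its intramolecular Diels–Alder reaction through the C1–C4 tether alone (Me2AlCl, CH2Cl2, −20 °C → rt, or PhMe, 200 °C) should give, by the ester-endo transition state, the trans-fused bicyclic ester F2 with C11 and C17 cis. HF·pyridine, then TsOH in warm toluene, removes the silyl group and closes the lactone, and the route is rejoined at 16.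

**Step 9.** Ring closure may lose to intermolecular acylation, because the thirteen-membered ring with three E alkenes is strained. The activated β-methyl enoic acid may also deconjugate through a vinylketene when the acyl group is held on DMAP for long. The fallback closes the ring by C–C bond formation and sets out from 10. Saponification (LiOH, THF/H2O) gives the iodo acid F3, which is esterified with 11 (EDC, DMAP, CH2Cl2) to the stannyl ester F4. An intramolecular Stille coupling at high dilution (Pd2(dba)3, AsPh3, DMF) then forms C6–C7 and returns to the route at 15.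

**Step 18.** The aqueous base may degrade 26 by ring opening or γ-deprotonation before transmetalation. Hydroboration may stay incomplete while the hydroxyl and carboxyl groups hold borane. The alkylpalladium intermediate may be lost by β-hydride elimination. The fallback builds the butenolide by olefination and alkene migration and sets out from 25. Double silylation (TBSCl, imidazole, DMF) gives the silyl ether silyl ester F5. Hydroboration (9-BBN) and oxidation with alkaline H2O2, which also hydrolyses the silyl ester, give the 12-alcohol F6. Dess–Martin oxidation gives the 12-aldehyde F7. A Horner–Wadsworth–Emmons reaction with diethyl (2-oxooxolan-3-yl)phosphonate (LiCl, DBU, MeCN) gives the α-alkylidene lactone F8. RhCl3·3H2O in hot ethanol moves the exocyclic alkene into the ring to give the butenolide silyl ether F9. HF·pyridine removes the silyl group and the route ends at 28.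

**Step 2.** Enantioface discrimination may be insufficient, because the enolate of 3 carries only a methyl group and a linear nitrile beside the ester, which gives the chiral cation little to grip. The fallback replaces catalyst control by a resolution and sets out from 3 and 4. Alkylation without the chiral catalyst (K2CO3, acetone) gives the racemic ester F10, and TFA in CH2Cl2 gives the racemic acid F11. Crystallisation with 1-phenylethylamine (whichever enantiomer gives the less soluble salt of the R acid) gives the salt F12, and acidification sets free the (R)-acid F13. Reduction through the mixed anhydride (i-BuOCOCl, N-methylmorpholine, THF, −15 °C; NaBH4, H2O) rejoins the route at 6.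

## Further compounds

F1 | step 10 | ethyl (2E,7S,8E,10E)-12-[(tert-butyldimethylsilyl)oxy]-7-cyano-3,7-dimethyldodeca-2,8,10-trienoate | CC(C)(C)[Si](C)(C)OC/C=C/C=C/[C@@](C)(C#N)CCC/C(C)=C/C(=O)OCC
F2 | step 10 | ethyl 17-[(tert-butyldimethylsilyl)oxy]-12,13,14,15,16-pentanor-8αH-labd-6-en-11-oate 19-nitrile (C11 β, C17 β, nitrile β) | C[C@]12CCC[C@](C)(C#N)[C@@H]1C=C[C@H](CO[Si](C)(C)C(C)(C)C)[C@@H]2C(=O)OCC
F3 | step 9 | (2E,7S,8E)-7-cyano-9-iodo-3,7-dimethylnona-2,8-dienoic acid | I/C=C/[C@@](C)(C#N)CCC/C(C)=C/C(=O)O
F4 | step 9 | (2E)-3-(tributylstannyl)prop-2-en-1-yl (2E,7S,8E)-7-cyano-9-iodo-3,7-dimethylnona-2,8-dienoate | I/C=C/[C@@](C)(C#N)CCC/C(C)=C/C(=O)OC/C=C/[Sn](CCCC)(CCCC)CCCC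
F5 | step 18 | tert-butyldimethylsilyl 17-[(tert-butyldimethylsilyl)oxy]-13,14,15,16-tetranor-8βH-labd-11-en-19-oate | C[C@]12CCC[C@](C)(C(=O)O[Si](C)(C)C(C)(C)C)[C@@H]1CC[C@@H](CO[Si](C)(C)C(C)(C)C)[C@@H]2C=C
F6 | step 18 | 17-[(tert-butyldimethylsilyl)oxy]-12-hydroxy-13,14,15,16-tetranor-8βH-labdan-19-oic acid | C[C@]12CCC[C@](C)(C(=O)O)[C@@H]1CC[C@@H](CO[Si](C)(C)C(C)(C)C)[C@@H]2CCO
F7 | step 18 | 17-[(tert-butyldimethylsilyl)oxy]-12-oxo-13,14,15,16-tetranor-8βH-labdan-19-oic acid | C[C@]12CCC[C@](C)(C(=O)O)[C@@H]1CC[C@@H](CO[Si](C)(C)C(C)(C)C)[C@@H]2CC=O
F8 | step 18 | 17-[(tert-butyldimethylsilyl)oxy]-8βH-labd-12-en-16,15-olid-19-oic acid (α-alkylidene lactone, either alkene geometry) | C[C@]12CCC[C@](C)(C(=O)O)[C@@H]1CC[C@@H](CO[Si](C)(C)C(C)(C)C)[C@@H]2CC=C1CCOC1=O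
F9 | step 18 | 17-[(tert-butyldimethylsilyl)oxy]-8βH-labd-13-en-16,15-olid-19-oic acid | C[C@]12CCC[C@](C)(C(=O)O)[C@@H]1CC[C@@H](CO[Si](C)(C)C(C)(C)C)[C@@H]2CCC1=CCOC1=O
F10 | step 2 | tert-butyl 2-cyano-2-methylpent-4-enoate (racemic) | CC(C)(C)OC(=O)C(C)(C#N)CC=C
F11 | step 2 | 2-cyano-2-methylpent-4-enoic acid (racemic) | OC(=O)C(C)(C#N)CC=C
F12 | step 2 | 1-phenylethylammonium (2R)-2-cyano-2-methylpent-4-enoate (one amine enantiomer, its stereocentre left unspecified in the SMILES) | [O-]C(=O)[C@@](C)(C#N)CC=C.CC([NH3+])c1ccccc1
F13 | step 2 | (2R)-2-cyano-2-methylpent-4-enoic acid | OC(=O)[C@@](C)(C#N)CC=C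
A1 | alternative 1 | 8-phenylmenthyl 3-oxo-12-(pivaloyloxy)-13,14,15,16-tetranorlabd-8(17)-en-19-oate | C[C@]12CCC(=O)[C@](C)(C(=O)O[C@@H]3C[C@H](C)CC[C@H]3C(C)(C)c3ccccc3)[C@@H]1CCC(=C)[C@@H]2CCOC(=O)C(C)(C)C
A2 | alternative 1 | (1R,2S,5R)-5-methyl-2-(2-phenylpropan-2-yl)cyclohexyl (6E,10E)-2,6,10-trimethyl-3-oxo-13-(pivaloyloxy)trideca-6,10-dienoate (C2 epimers) | CC(C(=O)O[C@@H]1C[C@H](C)CC[C@H]1C(C)(C)c1ccccc1)C(=O)CC/C(C)=C/CC/C(C)=C/CCOC(=O)C(C)(C)C
A3 | alternative 2 | methyl 17,17-dimethoxy-13,14,15,16-tetranorlabd-11-en-19-oate | C[C@]12CCC[C@](C)(C(=O)OC)[C@@H]1CC[C@@H](C(OC)OC)[C@@H]2C=C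
A4 | alternative 2 | methyl 17-methoxy-12-(trimethylsilyl)-8,9-seco-13,14,15,16-tetranorlabda-8(17),9(11)-dien-19-oate (enol ether as E/Z mixture) | C[C@]1(/C=C/C[Si](C)(C)C)CCC[C@](C)(C(=O)OC)[C@@H]1CCC=COC
A5 | alternative 3 | methyl 17-(tert-butyldimethylsilyloxy)labd-13-en-16,15-olid-19-oate | C[C@]12CCC[C@](C)(C(=O)OC)[C@@H]1CC[C@@H](CO[Si](C)(C)C(C)(C)C)[C@@H]2CCC1=CCOC1=O
A6 | alternative 3 | methyl 17-(tert-butyldimethylsilyloxy)-15-hydroxy-16-norlabd-13-yn-19-oate | C[C@]12CCC[C@](C)(C(=O)OC)[C@@H]1CC[C@@H](CO[Si](C)(C)C(C)(C)C)[C@@H]2CCC#CCO
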